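Readings and results are calculated on assumed constants, noise included.

**Steady pace.** The north run still holds 64% of its solid substrate at 30.0 min, and from 6.00 min to that reading its target grows at 0.792 mM min⁻¹. For the flask below, that pace gives 79.2%. This is the conversion number, pace times time over charge, a Damköhler number. It is less than the whole charge, so in my reckoning the flask is still feeding on its charge near the end.

| setting | south-west | north | flask |
|---|---|---|---|
| solid substrate | 0.025 M | 0.10 M | 0.050 M |
| gas phase | 17 mM (held) | 17 mM (held) | 17 mM (held) |
| remark | run made earlier | run made earlier |  |
| time |  |  | 50 min |

| run | time / min | target / % | solid substrate / % |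
|---|---|---|---|
| south-west | 2.50 | 4 | 77 |
| south-west | 8.00 | 13 | 38 |
| south-west | 15.0 | 35 | 1 |
| south-west | 20.0 | 49 | 4 |
| south-west | 30.0 | 69 | 0 |
| north | 6.00 | 3 | 88 |
| north | 12.0 | 10 | 83 |
| north | 20.0 | 14 | 71 |
| north | 25.0 | 18 | 69 |
| north | 30.0 | 22 | 64 |

(readings scatter by 2 percentage points)

- percentages count the solid substrate that a species holds: one side product counts as two
- solid, in amounts per volume of the solution: solid substrate
- at the start none of the gas is dissolved
- the earlier runs were read with a standard deviation of 2 percentage points
- steps thought possible: gas phase <-> dissolved gas; starting material + dissolved gas -> target; 2 dissolved gas -> homo dimer; solid substrate <-> starting material; starting material + target -> side product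
- at the start none of the solid substrate is in solution

* amount of target at 50 min, in percent of the solid substrate charged
* the change that raises the amount of target at 50 min, in percent of the solid substrate charged most ("none" if none brings more than 2 percentage points) (dusk / summer / noon / dawn / none)
* amount of target at 50 min, in percent of the solid substrate charged, after summer

- dusk: doubling the solubility of the solid substrate, all else as stated
- summer: doubling the dissolution coefficient of the solid substrate, all else as stated
- noon: doubling the saturation concentration of gas phase, all else as stated
- dawn: doubling the transfer coefficient of the gas phase, all else as stated

**One number?** The south-west run tests it. At 30.0 min its number is 95.0%, more than the 69% of target read there, with solid read at 0%. So in my reckoning the number is used only while solid stands in the flask. The north solid falls at 1.00 mM min⁻¹, and at that pace the flask's solid lasts 50.0 min, about the time asked. I therefore expect target a little under the number.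

**Forecast.** It gives 67% (range 58% to 75%), 79% after summer (range 68% to 88%) and noon as best: “Doubling gas saturation nearly doubles the rate constant”.

**Result.** The flask gives 74.5%, which is 7.5 percentage points above the forecast, with 81.1% after summer and noon best, gaining 18 points.

    gas phase ⇌ dissolved gas, rate k1*(csat - [dissolved gas]) (kL = 18.2 min⁻¹)
    starting material + dissolved gas → target (k = 3.42 M⁻¹ min⁻¹)
    2 dissolved gas → homo dimer (k = 4.24 M⁻¹ min⁻¹)
    solid substrate ⇌ starting material, rate k4*(cs4 - [starting material]) while solid is left; crystals form when [starting material] > cs4 (solubility = 23.0 mM, k = 0.125 min⁻¹)
    starting material + target → side product (k = 0.114 M⁻¹ min⁻¹)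

At 50.0 min the flask also holds 5.79% of side product. Target and side product together make 80.3%, beside a conversion number of 79.2%.

**Second flask.** The same charge read at 2.0 h has a number of 190%, above the whole charge, and at that pace the charge takes 63.2 min. That flask gives 91.0% of target, 8.73% of side product and 0.25% of the charge remaining.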